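**Retrosynthetic overview**

1. The target is a cyclohexane (C5–C10) that carries a vinyl group (C1=C2) on the quaternary C10 and a 2-propenal unit (C4(=C3)–C15HO) on the neighbouring C5. The hexa-1,5-diene C2=C1–C10–C5–C4=C3 built around the C5–C10 ring bond is a Cope retron, so C5–C10 is formed last by contracting a ten-membered (1(10)E,4Z)-germacradien-15-al whose trans-fused C7–C8 lactone fixes the chair.
2. Ten-membered ring: C6–C7 bond by intramolecular CrCl2-mediated allylation of a Z-enal by a 3-(bromomethyl)butenolide, which also creates the α-methylene lactone and C7. C6 is then reset by oxidation and peripheral hydride reduction.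
3. Butenolide with C8/C9: Sharpless epoxidation of a dienol, Ti(Oi-Pr)4-mediated opening at C9 by angelic acid (erythro, angelate installed directly), Bestmann-ylide ring closure, Morita–Baylis–Hillman hydroxymethylation, bromination.
4. Carbon chain: syn carbocupration of a 4-alkoxybut-2-ynoate with a homoprenylcopper reagent (fixes the C4=C5 geometry and the C15 oxygen), SeO2 oxidation of the E-methyl group (C9), Horner–Wadsworth–Emmons extension (C7, C8).
5. Order of ring formation: butenolide (five-membered), then the ten-membered carbocycle, then the six-membered ring by contraction of the ten-membered ring. A final desilylation gives the target.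

Key step: step 21

Remark: positions C1–C15 follow germacrane/elemane numbering; α/β refer to the usual drawing with H-7 α; PMB = 4-methoxybenzyl, TBS = tert-butyldimethylsilyl, TES = triethylsilyl, angelate = (2Z)-2-methylbut-2-enoate.

**Route**

Step 1
Reactants: 1 4-methoxybenzyl prop-2-yn-1-yl ether
Product: 3 ethyl 4-[(4-methoxybenzyl)oxy]but-2-ynoate, via lithium acetylide 2 (not isolated)
Conditions: n-BuLi, THF, −78 °C; then ClCO2Et, −78 → 0 °C
Reagents that add atoms: ethyl chloroformate, CCOC(=O)Cl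
Why: Deprotonation of the terminal alkyne and C-acylation of the lithium acetylide with a chloroformate is a standard alkynoate synthesis that creates no stereocentre.

Step 2
Reactants: 3 ethyl 4-[(4-methoxybenzyl)oxy]but-2-ynoate; 4 5-bromo-2-methylpent-2-ene
Product: 8 ethyl (2Z)-3-{[(4-methoxybenzyl)oxy]methyl}-7-methylocta-2,6-dienoate, via Grignard reagent 5 (not isolated), via organocopper reagent 6 (not isolated), via alkenylcopper adduct 7 (not isolated)
Conditions: 4, Mg, THF, 25 °C; CuBr·SMe2, THF, −40 °C; 3, −78 °C; MeOH, −78 °C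
Reagents that add atoms: none
Why: Carbocupration of an alkynoate at −78 °C is a syn addition and the alkenylcopper is protonated with retention, so the homoprenyl chain ends up trans and the CH2OPMB carbon (C15) cis to the ester carbon (C6), which is the 4Z geometry the ten-membered ring needs.

Step 3
Reactants: 8 ethyl (2Z)-3-{[(4-methoxybenzyl)oxy]methyl}-7-methylocta-2,6-dienoate
Product: 9 (2Z)-3-{[(4-methoxybenzyl)oxy]methyl}-7-methylocta-2,6-dien-1-ol
Conditions: i-Bu2AlH, CH2Cl2, −78 °C
Reagents that add atoms: none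
Why: 1,2-Reduction of the enoate by i-Bu2AlH should give the allylic alcohol (C6–OH) without touching the alkene geometry.

Step 4
Reactants: 9 (2Z)-3-{[(4-methoxybenzyl)oxy]methyl}-7-methylocta-2,6-dien-1-ol
Product: 10 TBS ether of 9
Conditions: TBSCl, imidazole, CH2Cl2, 0 °C
Reagents that add atoms: tert-butyldimethylsilyl chloride, CC(C)(C)[Si](C)(C)Cl
Why: Silylation under imidazole conditions differentiates the C6 oxygen (TBS) from the C15 oxygen (PMB) for the later orthogonal unmasking.

Step 5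
Reactants: 10 TBS ether of 9
Product: 12 (2E,6Z)-8-[(tert-butyldimethylsilyl)oxy]-6-{[(4-methoxybenzyl)oxy]methyl}-2-methylocta-2,6-dienal, via allylic alcohol 11 (not isolated)
Conditions: SeO2 (0.5 equiv), t-BuOOH, CH2Cl2, 0 → 25 °C; then MnO2, CH2Cl2, 25 °C
Reagents that add atoms: tert-butyl hydroperoxide, CC(C)(C)OO
Why: SeO2 allylic oxidation (ene reaction then [2,3]-shift) should attack the E-methyl group of the electron-rich terminal trisubstituted alkene, the other alkene being deactivated by two allylic C–O bonds, and MnO2 completes the oxidation to the E-enal (C9).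

Step 6
Reactants: 12 (2E,6Z)-dienal; 13 triethyl phosphonoacetate
Product: 14 ethyl (2E,4E,8Z)-10-[(tert-butyldimethylsilyl)oxy]-8-{[(4-methoxybenzyl)oxy]methyl}-4-methyldeca-2,4,8-trienoate
Conditions: LiCl, DBU, MeCN, 0 → 25 °C
Reagents that add atoms: none
Why: The Horner–Wadsworth–Emmons reaction of a stabilized phosphonate under mild amine/LiCl conditions should add C8 and C7 as an E-enoate.

Step 7
Reactants: 14 ethyl (2E,4E,8Z)-trienoate
Product: 15 (2E,4E,8Z)-10-[(tert-butyldimethylsilyl)oxy]-8-{[(4-methoxybenzyl)oxy]methyl}-4-methyldeca-2,4,8-trien-1-ol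
Conditions: i-Bu2AlH, CH2Cl2, −78 °C
Reagents that add atoms: none
Why: 1,2-Reduction of the dienoate gives the dienol whose primary hydroxyl (on C7) will direct the epoxidation.

Step 8
Reactants: 15 (2E,4E,8Z)-trienol
Product: 16 {(2R,3R)-3-[(2E,6Z)-8-[(tert-butyldimethylsilyl)oxy]-6-{[(4-methoxybenzyl)oxy]methyl}octa-2,6-dien-2-yl]oxiran-2-yl}methanol
Conditions: Ti(Oi-Pr)4 (0.1 equiv), D-(−)-diethyl tartrate, t-BuOOH, 4 Å MS, CH2Cl2, −25 °C
Reagents that add atoms: tert-butyl hydroperoxide, CC(C)(C)OO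
Why: The Sharpless asymmetric epoxidation oxidizes only the hydroxyl-directed C8=C9 alkene, and the D-(−)-tartrate ligand should give the (2R,3R)-epoxy alcohol, which fixes the absolute configuration at C8 and the face opened at C9.

Step 9
Reactants: 16 (2R,3R)-epoxy alcohol; 17 angelic acid
Product: 18 (2R,3S,4E,8Z)-10-[(tert-butyldimethylsilyl)oxy]-1,2-dihydroxy-8-{[(4-methoxybenzyl)oxy]methyl}-4-methyldeca-4,8-dien-3-yl angelate
Conditions: Ti(Oi-Pr)4 (1.5 equiv), CH2Cl2, 25 °C
Reagents that add atoms: none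
Why: Ti(Oi-Pr)4-mediated opening of a 2,3-epoxy alcohol by a carboxylic acid occurs at C3 (here C9, also allylic) with inversion, so C9 receives the angelate with the S configuration and the erythro C8/C9 relationship while C8 keeps the epoxide oxygen.

Step 10
Reactants: 18 diol monoangelate; 19 (triphenylphosphoranylidene)ketene
Product: 22 (1S,2E,6Z)-8-[(tert-butyldimethylsilyl)oxy]-6-{[(4-methoxybenzyl)oxy]methyl}-2-methyl-1-[(2R)-5-oxo-2,5-dihydrofuran-2-yl]octa-2,6-dien-1-yl angelate, via α-hydroxy aldehyde 20 (not isolated), via phosphoranylidene ester 21 (not isolated)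
Conditions: TEMPO (0.1 equiv), PhI(OAc)2, CH2Cl2, 25 °C; aqueous NaHCO3 wash; then 19, PhMe, 80 °C
Reagents that add atoms: none
Why: Nitroxyl-catalysed oxidation is selective for the primary hydroxyl, the secondary hydroxyl then adds to the cumulated ylide, and the resulting ester ylide closes the butenolide by an intramolecular Wittig reaction under neutral conditions, the ring enforcing the cis alkene and leaving C8 untouched.

Step 11
Reactants: 22 butenolide
Product: 23 (1S,2E,6Z)-8-[(tert-butyldimethylsilyl)oxy]-1-[(2R)-4-(hydroxymethyl)-5-oxo-2,5-dihydrofuran-2-yl]-6-{[(4-methoxybenzyl)oxy]methyl}-2-methylocta-2,6-dien-1-yl angelate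
Conditions: aq. CH2O, PBu3 (0.2 equiv), THF, 25 °C
Reagents that add atoms: formaldehyde, C=O
Why: Morita–Baylis–Hillman hydroxymethylation under nucleophilic phosphine catalysis installs C13 at the α-carbon of the butenolide without a Brønsted base that could deprotonate C8.

Step 12
Reactants: 23 hydroxymethyl butenolide
Product: 24 (1S,2E,6Z)-1-[(2R)-4-(bromomethyl)-5-oxo-2,5-dihydrofuran-2-yl]-8-[(tert-butyldimethylsilyl)oxy]-6-{[(4-methoxybenzyl)oxy]methyl}-2-methylocta-2,6-dien-1-yl angelate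
Conditions: CBr4, PPh3, CH2Cl2, 0 °C
Reagents that add atoms: carbon tetrabromide, BrC(Br)(Br)Br
Why: The Appel reaction converts the primary allylic alcohol into the allylic bromide under neutral conditions.

Step 13
Reactants: 24 bromomethyl butenolide
Product: 25 (1S,2E,6Z)-1-[(2R)-4-(bromomethyl)-5-oxo-2,5-dihydrofuran-2-yl]-8-hydroxy-6-{[(4-methoxybenzyl)oxy]methyl}-2-methylocta-2,6-dien-1-yl angelate
Conditions: HF·pyridine, pyridine, THF, 0 °C
Reagents that add atoms: none
Why: Buffered HF·pyridine cleaves the primary allylic TBS ether while the PMB ether, the allylic bromide and both esters should survive.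

Step 14
Reactants: 25 allylic alcohol
Product: 26 (1S,2E,6Z)-1-[(2R)-4-(bromomethyl)-5-oxo-2,5-dihydrofuran-2-yl]-6-{[(4-methoxybenzyl)oxy]methyl}-2-methyl-8-oxoocta-2,6-dien-1-yl angelate
Conditions: MnO2, CH2Cl2, 25 °C
Reagents that add atoms: none
Why: MnO2 oxidizes the primary allylic alcohol to the enal (C6) under neutral conditions with retention of the Z geometry.

Step 15
Reactants: 26 bromo enal
Product: 28 9α-angeloyloxy-6α-hydroxy-15-[(4-methoxybenzyl)oxy]germacra-1(10)E,4Z,11(13)-trien-12,8α-olide (6α epimer expected to prevail; 6β epimer carried along), via allylchromium species 27 (not isolated)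
Conditions: CrCl2 (6 equiv), THF, 25 °C, slow addition of 26 (final 2 mM)
Reagents that add atoms: none
Why: Chromium dichloride-mediated intramolecular carbonyl allylation (Nozaki–Hiyama type, the established way to close the ten-membered ring of germacranolides) should join C6 and C7 with allylic transposition to give the α-methylene lactone, C7 being set by attack on the butenolide face anti to the C9-bearing substituent at C8 (trans lactone), while the C6 configuration is immaterial because it is reset in steps 16 and 17.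

Step 16
Reactants: 28 germacranolide alcohol
Product: 29 9α-angeloyloxy-15-[(4-methoxybenzyl)oxy]-6-oxogermacra-1(10)E,4Z,11(13)-trien-12,8α-olide
Conditions: Dess–Martin periodinane, NaHCO3, CH2Cl2, 0 → 25 °C
Reagents that add atoms: none
Why: Buffered Dess–Martin oxidation converts both C6 epimers into the same enone without strong acid or base that could move the exocyclic alkene.

Step 17
Reactants: 29 6-ketone
Product: 30 9α-angeloyloxy-6β-hydroxy-15-[(4-methoxybenzyl)oxy]germacra-1(10)E,4Z,11(13)-trien-12,8α-olide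
Conditions: NaBH4, CeCl3·7H2O, MeOH, −78 °C
Reagents that add atoms: none
Why: Luche reduction gives 1,2-reduction of the enone, and because the C14 methyl group and the C15 CH2OPMB group both lie over the β face of the C6 carbonyl in the crossed ring conformation, hydride should add from the open peripheral α face to give the 6β-alcohol.

Step 18
Reactants: 30 6β-alcohol
Product: 31 9α-angeloyloxy-15-[(4-methoxybenzyl)oxy]-6β-(triethylsilyloxy)germacra-1(10)E,4Z,11(13)-trien-12,8α-olide
Conditions: TESOTf, 2,6-lutidine, CH2Cl2, −78 °C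
Reagents that add atoms: triethylsilyl trifluoromethanesulfonate, CC[Si](CC)(CC)OS(=O)(=O)C(F)(F)F
Why: Silylation masks the 6-hydroxyl, which would otherwise form a cyclic hemiacetal (and then a furan) with the cis-disposed C15 aldehyde made in step 20.

Step 19
Reactants: 31 TES ether
Product: 32 9α-angeloyloxy-15-hydroxy-6β-(triethylsilyloxy)germacra-1(10)E,4Z,11(13)-trien-12,8α-olide
Conditions: DDQ, CH2Cl2/pH 7 buffer, 0 °C
Reagents that add atoms: none
Why: Oxidative cleavage of the PMB ether by DDQ under buffered conditions frees the C15 alcohol without acid, which the transannularly reactive 1(10),4-diene would not tolerate.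

Step 20
Reactants: 32 allylic alcohol
Product: 33 9α-angeloyloxy-15-oxo-6β-(triethylsilyloxy)germacra-1(10)E,4Z,11(13)-trien-12,8α-olide
Conditions: Dess–Martin periodinane, NaHCO3, CH2Cl2, 0 °C
Reagents that add atoms: none
Why: Dess–Martin oxidation of the primary allylic alcohol gives the C4 formyl group, whose Z relationship to C6 is held by the ring.

Step 21
Reactants: 33 germacranolide aldehyde
Product: 34 9α-angeloyloxy-15-oxo-6β-(triethylsilyloxy)elema-1,3,11(13)-trien-12,8α-olide
Conditions: PhMe, 100 °C, BHT (cat.), sealed tube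
Reagents that add atoms: none
Why: Heating 33 triggers a thermal [3,3]-sigmatropic (Cope) rearrangement of the cyclodeca-1(10),4-diene, in which the C2–C3 σ-bond breaks while C5 and C10 bond across the ring, so the ten-membered ring contracts to the cyclohexane and releases the vinyl (C1=C2) and 2-propenal (C3=C4–C15HO) groups. The closest known reaction type is the germacranolide-to-elemanolide Cope rearrangement, which is eased when C4 carries a formyl group because the diene is conjugated and the enal is retained as an acrolein unit. The six-membered ring is closed by concerted transannular C–C bond formation through a chair-like six-centre transition state, that is, a ring contraction from ten to six members and not a nucleophile-onto-electrophile closure. C10 (quaternary) and C5 are set together: the E geometry of both ring alkenes places C9 and C6 pseudo-equatorial and C14 and H-5 pseudo-axial in the chair, so vinyl and propenal become trans and methyl and H-5 anti, and the trans-fused C7–C8 lactone allows only the one chair in which its two ring bonds are equatorial, which fixes the absolute sense as 10β-methyl and 5α-H. The step needs chair over boat selectivity and a single diastereomeric chair, both secured by the alkene geometry and the lactone, and it needs the aldehyde to stay free, which the 6-O-triethylsilyl group secures by blocking hemiacetal formation. The reaction is unimolecular and neutral, so the angelate, the α-methylene lactone and the silyl ether should be untouched.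

Step 22
Reactants: 34 elemanolide TES ether
Product: 35 9α-angeloyloxy-6β-hydroxy-15-oxoelema-1,3,11(13)-trien-12,8α-olide (target)
Conditions: HF·pyridine, pyridine, THF, 0 °C
Reagents that add atoms: none
Why: Buffered HF·pyridine removes the secondary TES ether under conditions that the enal, the α-methylene lactone and the angelate should tolerate, and no stereocentre is affected.

**Compound list**

1 | 4-methoxybenzyl prop-2-yn-1-yl ether | C#CCOCc1ccc(OC)cc1 | starting material
2 | lithium acetylide of 1 | [Li]C#CCOCc1ccc(OC)cc1 | intermediate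
3 | ethyl 4-[(4-methoxybenzyl)oxy]but-2-ynoate | CCOC(=O)C#CCOCc1ccc(OC)cc1 | intermediate
4 | 5-bromo-2-methylpent-2-ene | CC(C)=CCCBr | starting material
5 | (4-methylpent-3-en-1-yl)magnesium bromide | CC(C)=CCC[Mg]Br | intermediate
6 | (4-methylpent-3-en-1-yl)copper (MgBr2/SMe2 complex) | CC(C)=CCC[Cu] | intermediate
7 | syn-carbocupration adduct (copper on C5, cis to the homoprenyl group) | CCOC(=O)/C([Cu])=C(\COCc1ccc(OC)cc1)CCC=C(C)C | intermediate
8 | ethyl (2Z)-3-{[(4-methoxybenzyl)oxy]methyl}-7-methylocta-2,6-dienoate | CCOC(=O)/C=C(\COCc1ccc(OC)cc1)CCC=C(C)C | intermediate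
9 | (2Z)-3-{[(4-methoxybenzyl)oxy]methyl}-7-methylocta-2,6-dien-1-ol | OC/C=C(\COCc1ccc(OC)cc1)CCC=C(C)C | intermediate
10 | TBS ether of 9 | CC(C)(C)[Si](C)(C)OC/C=C(\COCc1ccc(OC)cc1)CCC=C(C)C | intermediate
11 | (2E,6Z)-8-[(tert-butyldimethylsilyl)oxy]-6-{[(4-methoxybenzyl)oxy]methyl}-2-methylocta-2,6-dien-1-ol | CC(C)(C)[Si](C)(C)OC/C=C(\COCc1ccc(OC)cc1)CC/C=C(\C)CO | intermediate
12 | (2E,6Z)-8-[(tert-butyldimethylsilyl)oxy]-6-{[(4-methoxybenzyl)oxy]methyl}-2-methylocta-2,6-dienal | CC(C)(C)[Si](C)(C)OC/C=C(\COCc1ccc(OC)cc1)CC/C=C(\C)C=O | intermediate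
13 | triethyl phosphonoacetate | CCOC(=O)CP(=O)(OCC)OCC | starting material
14 | ethyl (2E,4E,8Z)-10-[(tert-butyldimethylsilyl)oxy]-8-{[(4-methoxybenzyl)oxy]methyl}-4-methyldeca-2,4,8-trienoate | CC(C)(C)[Si](C)(C)OC/C=C(\COCc1ccc(OC)cc1)CC/C=C(\C)/C=C/C(=O)OCC | intermediate
15 | (2E,4E,8Z)-10-[(tert-butyldimethylsilyl)oxy]-8-{[(4-methoxybenzyl)oxy]methyl}-4-methyldeca-2,4,8-trien-1-ol | CC(C)(C)[Si](C)(C)OC/C=C(\COCc1ccc(OC)cc1)CC/C=C(\C)/C=C/CO | intermediate
16 | {(2R,3R)-3-[(2E,6Z)-8-[(tert-butyldimethylsilyl)oxy]-6-{[(4-methoxybenzyl)oxy]methyl}octa-2,6-dien-2-yl]oxiran-2-yl}methanol | CC(C)(C)[Si](C)(C)OC/C=C(\COCc1ccc(OC)cc1)CC/C=C(\C)[C@H]1O[C@@H]1CO | intermediate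
17 | angelic acid ((2Z)-2-methylbut-2-enoic acid) | C/C=C(/C)C(=O)O | starting material
18 | (2R,3S,4E,8Z)-10-[(tert-butyldimethylsilyl)oxy]-1,2-dihydroxy-8-{[(4-methoxybenzyl)oxy]methyl}-4-methyldeca-4,8-dien-3-yl angelate | CC(C)(C)[Si](C)(C)OC/C=C(\COCc1ccc(OC)cc1)CC/C=C(\C)[C@H](OC(=O)/C(C)=C\C)[C@H](O)CO | intermediate
19 | (triphenylphosphoranylidene)ketene (Bestmann ylide) | O=C=C=P(c1ccccc1)(c1ccccc1)c1ccccc1 | starting material
20 | (2S,3S,4E,8Z)-10-[(tert-butyldimethylsilyl)oxy]-2-hydroxy-8-{[(4-methoxybenzyl)oxy]methyl}-4-methyl-1-oxodeca-4,8-dien-3-yl angelate | CC(C)(C)[Si](C)(C)OC/C=C(\COCc1ccc(OC)cc1)CC/C=C(\C)[C@H](OC(=O)/C(C)=C\C)[C@H](O)C=O | intermediate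
21 | 2-O-[(triphenylphosphoranylidene)acetyl] derivative of 20 | CC(C)(C)[Si](C)(C)OC/C=C(\COCc1ccc(OC)cc1)CC/C=C(\C)[C@H](OC(=O)/C(C)=C\C)[C@H](OC(=O)C=P(c1ccccc1)(c1ccccc1)c1ccccc1)C=O | intermediate
22 | (1S,2E,6Z)-8-[(tert-butyldimethylsilyl)oxy]-6-{[(4-methoxybenzyl)oxy]methyl}-2-methyl-1-[(2R)-5-oxo-2,5-dihydrofuran-2-yl]octa-2,6-dien-1-yl angelate | CC(C)(C)[Si](C)(C)OC/C=C(\COCc1ccc(OC)cc1)CC/C=C(\C)[C@H](OC(=O)/C(C)=C\C)[C@@H]1OC(=O)C=C1 | intermediate
23 | (1S,2E,6Z)-8-[(tert-butyldimethylsilyl)oxy]-1-[(2R)-4-(hydroxymethyl)-5-oxo-2,5-dihydrofuran-2-yl]-6-{[(4-methoxybenzyl)oxy]methyl}-2-methylocta-2,6-dien-1-yl angelate | CC(C)(C)[Si](C)(C)OC/C=C(\COCc1ccc(OC)cc1)CC/C=C(\C)[C@H](OC(=O)/C(C)=C\C)[C@@H]1OC(=O)C(CO)=C1 | intermediate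
24 | (1S,2E,6Z)-1-[(2R)-4-(bromomethyl)-5-oxo-2,5-dihydrofuran-2-yl]-8-[(tert-butyldimethylsilyl)oxy]-6-{[(4-methoxybenzyl)oxy]methyl}-2-methylocta-2,6-dien-1-yl angelate | CC(C)(C)[Si](C)(C)OC/C=C(\COCc1ccc(OC)cc1)CC/C=C(\C)[C@H](OC(=O)/C(C)=C\C)[C@@H]1OC(=O)C(CBr)=C1 | intermediate
25 | (1S,2E,6Z)-1-[(2R)-4-(bromomethyl)-5-oxo-2,5-dihydrofuran-2-yl]-8-hydroxy-6-{[(4-methoxybenzyl)oxy]methyl}-2-methylocta-2,6-dien-1-yl angelate | OC/C=C(\COCc1ccc(OC)cc1)CC/C=C(\C)[C@H](OC(=O)/C(C)=C\C)[C@@H]1OC(=O)C(CBr)=C1 | intermediate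
26 | (1S,2E,6Z)-1-[(2R)-4-(bromomethyl)-5-oxo-2,5-dihydrofuran-2-yl]-6-{[(4-methoxybenzyl)oxy]methyl}-2-methyl-8-oxoocta-2,6-dien-1-yl angelate | O=C/C=C(\COCc1ccc(OC)cc1)CC/C=C(\C)[C@H](OC(=O)/C(C)=C\C)[C@@H]1OC(=O)C(CBr)=C1 | intermediate
27 | allylchromium dichloride derived from 26 | O=C/C=C(\COCc1ccc(OC)cc1)CC/C=C(\C)[C@H](OC(=O)/C(C)=C\C)[C@@H]1OC(=O)C(C[Cr](Cl)Cl)=C1 | intermediate
28 | 9α-angeloyloxy-6α-hydroxy-15-[(4-methoxybenzyl)oxy]germacra-1(10)E,4Z,11(13)-trien-12,8α-olide (6α epimer drawn) | C1/C=C(\C)[C@H](OC(=O)/C(C)=C\C)[C@@H]2OC(=O)C(=C)[C@H]2[C@H](O)/C=C(COCc3ccc(OC)cc3)/C1 | intermediate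
29 | 9α-angeloyloxy-15-[(4-methoxybenzyl)oxy]-6-oxogermacra-1(10)E,4Z,11(13)-trien-12,8α-olide | C1/C=C(\C)[C@H](OC(=O)/C(C)=C\C)[C@@H]2OC(=O)C(=C)[C@H]2C(=O)/C=C(COCc3ccc(OC)cc3)/C1 | intermediate
30 | 9α-angeloyloxy-6β-hydroxy-15-[(4-methoxybenzyl)oxy]germacra-1(10)E,4Z,11(13)-trien-12,8α-olide | C1/C=C(\C)[C@H](OC(=O)/C(C)=C\C)[C@@H]2OC(=O)C(=C)[C@H]2[C@@H](O)/C=C(COCc3ccc(OC)cc3)/C1 | intermediate
31 | 9α-angeloyloxy-15-[(4-methoxybenzyl)oxy]-6β-(triethylsilyloxy)germacra-1(10)E,4Z,11(13)-trien-12,8α-olide | C1/C=C(\C)[C@H](OC(=O)/C(C)=C\C)[C@@H]2OC(=O)C(=C)[C@H]2[C@@H](O[Si](CC)(CC)CC)/C=C(COCc3ccc(OC)cc3)/C1 | intermediate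
32 | 9α-angeloyloxy-15-hydroxy-6β-(triethylsilyloxy)germacra-1(10)E,4Z,11(13)-trien-12,8α-olide | C1/C=C(\C)[C@H](OC(=O)/C(C)=C\C)[C@@H]2OC(=O)C(=C)[C@H]2[C@@H](O[Si](CC)(CC)CC)/C=C(CO)/C1 | intermediate
33 | 9α-angeloyloxy-15-oxo-6β-(triethylsilyloxy)germacra-1(10)E,4Z,11(13)-trien-12,8α-olide | C1/C=C(\C)[C@H](OC(=O)/C(C)=C\C)[C@@H]2OC(=O)C(=C)[C@H]2[C@@H](O[Si](CC)(CC)CC)/C=C(C=O)/C1 | intermediate
34 | 9α-angeloyloxy-15-oxo-6β-(triethylsilyloxy)elema-1,3,11(13)-trien-12,8α-olide | C=C[C@]1(C)[C@H](OC(=O)/C(C)=C\C)[C@@H]2OC(=O)C(=C)[C@H]2[C@@H](O[Si](CC)(CC)CC)[C@H]1C(=C)C=O | intermediate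
35 | 9α-angeloyloxy-6β-hydroxy-15-oxoelema-1,3,11(13)-trien-12,8α-olide (5R,6S,7S,8R,9S,10S) | C=C[C@]1(C)[C@H](OC(=O)/C(C)=C\C)[C@@H]2OC(=O)C(=C)[C@H]2[C@@H](O)[C@H]1C(=C)C=O | target

**Step count and risks**

Total step count: 22. Longest linear sequence: 22 steps (from 1; compounds 4, 13, 17 and 19 each enter in one step).

Steps most likely to fail:

1. Step 15 (ring closure). Oligomerization may outrun the ten-membered ring closure, or the tethered aldehyde may attack the butenolide face syn to the tether and give the cis-fused lactone (wrong C7), because the rigid butenolide restricts the geometry of approach. The fallback changes the precursor class and the order of lactone and ring formation; it sets out from 18 and comes back to the route at 29. Compound 18 is oxidized to 20 as in step 10 and silylated (TBSOTf, 2,6-lutidine) to the α-silyloxy aldehyde F1. Addition of the [α-(methoxycarbonyl)vinyl]alane made from methyl propiolate, i-Bu2AlH and HMPA gives the Morita–Baylis–Hillman-type allylic alcohol F2, and NBS/Me2S converts it with allylic transposition into the open-chain (Z)-2-(bromomethyl)enoate F3. HF·pyridine frees the primary allylic alcohol F4 and MnO2 gives the enal F5. CrCl2 under high dilution then closes the ten-membered ring to the hydroxy ester F6; this flexible 2-(alkoxycarbonyl)allyl bromide is the substrate type with direct precedent for germacrane ring closure. Dess–Martin oxidation gives the ketone F7, in which C7 is α to the ketone and can equilibrate. Aqueous HF in MeCN followed by a trace of camphorsulfonic acid removes the C8 silyl ether and lactonizes the freed hydroxyl onto the methyl ester to give the trans-fused lactone 29.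

2. Step 17 (C6 reduction). Hydride may add with poor facial selectivity and return the 6α-alcohol, or 1,4-reduction of the α-methylene lactone may compete. The fallback replaces redox by SN2 inversion; it sets out from 28 (6α-alcohol) and comes back at 30. A Mitsunobu reaction of 28 with chloroacetic acid (PPh3, diisopropyl azodicarboxylate, PhMe, 0 °C) gives the inverted 6β-chloroacetate F8. Thiourea and NaHCO3 in EtOH then remove the chloroacetyl group selectively beside the angelate and the lactone to give 30; steps 16 and 17 are skipped.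

3. Step 11 (hydroxymethylation). Deprotonation of the butenolide at C8 during the nucleophile-catalysed reaction may lead to loss of the C9 angelate by elimination or to epimerization at C8, or the reaction may stall. The fallback builds the bromomethyl butenolide by ring-closing metathesis; it sets out from 18 and comes back at 24. Compound 18 is oxidized to 20 as in step 10, and Takai methylenation (CH2I2, Zn, Ti(Oi-Pr)4, THF) gives the vinyl carbinol F9. Acylation with 2-(bromomethyl)acryloyl chloride and 2,6-lutidine gives the diene ester F10. Ring-closing metathesis with the second-generation Hoveyda–Grubbs catalyst in PhMe at 80 °C closes the butenolide to 24, so 22 and 23 are bypassed.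

Further compounds
F1 | step 15 | (2S,3S,4E,8Z)-2,10-bis[(tert-butyldimethylsilyl)oxy]-8-{[(4-methoxybenzyl)oxy]methyl}-4-methyl-1-oxodeca-4,8-dien-3-yl angelate | CC(C)(C)[Si](C)(C)OC/C=C(\COCc1ccc(OC)cc1)CC/C=C(\C)[C@H](OC(=O)/C(C)=C\C)[C@H](O[Si](C)(C)C(C)(C)C)C=O
F2 | step 15 | methyl 5-angeloyloxy-4,12-bis[(tert-butyldimethylsilyl)oxy]-3-hydroxy-10-{[(4-methoxybenzyl)oxy]methyl}-6-methyl-2-methylidenedodeca-6,10-dienoate (C3 epimers; C4 and C5 as in F1) | CC(C)(C)[Si](C)(C)OC/C=C(\COCc1ccc(OC)cc1)CC/C=C(\C)[C@H](OC(=O)/C(C)=C\C)[C@H](O[Si](C)(C)C(C)(C)C)C(O)C(=C)C(=O)OC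
F3 | step 15 | methyl (2Z,6E,10Z)-5-angeloyloxy-2-(bromomethyl)-4,12-bis[(tert-butyldimethylsilyl)oxy]-10-{[(4-methoxybenzyl)oxy]methyl}-6-methyldodeca-2,6,10-trienoate | CC(C)(C)[Si](C)(C)OC/C=C(\COCc1ccc(OC)cc1)CC/C=C(\C)[C@H](OC(=O)/C(C)=C\C)[C@H](O[Si](C)(C)C(C)(C)C)/C=C(\CBr)C(=O)OC
F4 | step 15 | 12-hydroxy analogue of F3 (primary silyl ether removed) | OC/C=C(\COCc1ccc(OC)cc1)CC/C=C(\C)[C@H](OC(=O)/C(C)=C\C)[C@H](O[Si](C)(C)C(C)(C)C)/C=C(\CBr)C(=O)OC
F5 | step 15 | 12-oxo analogue of F3 (enal) | O=C/C=C(\COCc1ccc(OC)cc1)CC/C=C(\C)[C@H](OC(=O)/C(C)=C\C)[C@H](O[Si](C)(C)C(C)(C)C)/C=C(\CBr)C(=O)OC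
F6 | step 15 | methyl 9α-angeloyloxy-8α-[(tert-butyldimethylsilyl)oxy]-6-hydroxy-15-[(4-methoxybenzyl)oxy]germacra-1(10)E,4Z,11(13)-trien-12-oate (C6 and C7 not defined) | C1/C=C(\C)[C@H](OC(=O)/C(C)=C\C)[C@H](O[Si](C)(C)C(C)(C)C)C(C(=C)C(=O)OC)C(O)/C=C(COCc2ccc(OC)cc2)/C1
F7 | step 15 | methyl 9α-angeloyloxy-8α-[(tert-butyldimethylsilyl)oxy]-15-[(4-methoxybenzyl)oxy]-6-oxogermacra-1(10)E,4Z,11(13)-trien-12-oate (C7 equilibrating) | C1/C=C(\C)[C@H](OC(=O)/C(C)=C\C)[C@H](O[Si](C)(C)C(C)(C)C)C(C(=C)C(=O)OC)C(=O)/C=C(COCc2ccc(OC)cc2)/C1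
F8 | step 17 | 9α-angeloyloxy-6β-(chloroacetoxy)-15-[(4-methoxybenzyl)oxy]germacra-1(10)E,4Z,11(13)-trien-12,8α-olide | C1/C=C(\C)[C@H](OC(=O)/C(C)=C\C)[C@@H]2OC(=O)C(=C)[C@H]2[C@@H](OC(=O)CCl)/C=C(COCc3ccc(OC)cc3)/C1
F9 | step 11 | (3R,4S,5E,9Z)-11-[(tert-butyldimethylsilyl)oxy]-3-hydroxy-9-{[(4-methoxybenzyl)oxy]methyl}-5-methylundeca-1,5,9-trien-4-yl angelate | CC(C)(C)[Si](C)(C)OC/C=C(\COCc1ccc(OC)cc1)CC/C=C(\C)[C@H](OC(=O)/C(C)=C\C)[C@H](O)C=C
F10 | step 11 | 3-O-[2-(bromomethyl)acryloyl] derivative of F9 | CC(C)(C)[Si](C)(C)OC/C=C(\COCc1ccc(OC)cc1)CC/C=C(\C)[C@H](OC(=O)/C(C)=C\C)[C@H](OC(=O)C(=C)CBr)C=C
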